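The target is a diarylmethane whose CH2 carbon is bonded to C1 of ring A (3-bromo-4-hydroxyphenyl) and C1 of ring B (3,5-dibromo-4-hydroxyphenyl), each para to a phenolic OH. One more bromine at C5 of ring A would make the rings identical, so both CH2–aryl bonds are disconnected at once to formaldehyde and two molecules of 2,6-dibromophenol, whose bromines at C2 and C6 leave only the para carbon open. The acid-mediated condensation builds the whole skeleton and brings in every bromine the target needs in one operation. A single chelation-assisted bromine–magnesium exchange on the bis-MOM ether, protonation and acidolysis then remove the surplus bromine, any of the four being equivalent.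

Key step: step 1

Assumption: formaldehyde 2 is charged as paraformaldehyde, which cracks to the monomer in the acidic medium of step 1.

Step 1
Reactants: 1 2,6-dibromophenol (2.1 equiv); 2 formaldehyde (1.0 equiv, as paraformaldehyde)
Product: 4 bis(3,5-dibromo-4-hydroxyphenyl)methane, via 3,5-dibromo-4-hydroxybenzyl alcohol 3 (not isolated)
Conditions: (CH2O)n, conc. H2SO4, AcOH, 0 °C to 50 °C
Reagents that add atoms: none
Why: Paraformaldehyde depolymerises in acid and protonated formaldehyde attacks C4 of 1, the only activated ring carbon not carrying bromine, to give benzylic alcohol 3 (electrophilic aromatic hydroxymethylation). In the acid 3 loses water to a para-hydroxybenzyl cation, the O-protonated form of a para-quinone methide, and a second molecule of 1 adds through its C4, so that the two CH2–aryl bonds, later CH2–C1 of ring A and CH2–C1 of ring B, both arise in one flask. The closest known reaction type is the acid-catalysed Friedel–Crafts condensation of phenols with formaldehyde to bisphenol F and its 2,6-disubstituted congeners. No ring is closed and no stereocentre is formed. The step needs exclusive para attack and a clean stop at the dimer: the bromines at C2 and C6 block both ortho carbons, the hydroxyl group directs to C4, and product 4 has no free ortho or para position left, so that chain growth to oligomers is excluded. A slight excess of 1 should consume 3 completely.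

Step 2
Reactants: 4 bis(3,5-dibromo-4-hydroxyphenyl)methane
Product: 5 bis[3,5-dibromo-4-(methoxymethoxy)phenyl]methane
Conditions: MOMCl (2.6 equiv), iPr2NEt (3 equiv), CH2Cl2, 0 °C to rt
Reagents that add atoms: chloromethyl methyl ether (MOMCl), COCCl
Why: The phenols of 4, made acidic by their flanking bromines, are deprotonated by the amine and O-alkylated by the highly electrophilic chloromethyl ether (Williamson-type MOM ether formation), while the aryl bromides and the diarylmethane bridge are inert to these conditions.

Step 3
Reactants: 5 bis[3,5-dibromo-4-(methoxymethoxy)phenyl]methane
Product: 8 target 2,6-dibromo-4-(3-bromo-4-hydroxybenzyl)phenol, via arylmagnesium chloride 6 (not isolated), via tribromide bis-MOM ether 7 (not isolated)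
Conditions: iPrMgCl·LiCl (0.9 equiv), THF, 0 °C to rt; MeOH; then conc. HCl, MeOH, 50 °C
Reagents that add atoms: none
Why: A halogen–magnesium exchange with iPrMgCl·LiCl, assisted by chelation and induction from the neighbouring OMOM group, should convert one of the four equivalent C–Br bonds of 5 into the arylmagnesium 6, whose negative charge shuts down a second exchange on the same ring, after which protonation by MeOH gives 7 and acid-catalysed acetal exchange with MeOH releases both phenols without touching the remaining C–Br bonds; the reagent is kept below one equivalent so that over-exchange on the other ring stays small, and unreacted material, returned as 4 after chromatography of the free phenols, is recycled to step 2.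

Compound list
1 | 2,6-dibromophenol | Oc1c(Br)cccc1Br | starting material
2 | formaldehyde (used as paraformaldehyde) | C=O | starting material
3 | 3,5-dibromo-4-hydroxybenzyl alcohol, formed in the flask and not isolated | OCc1cc(Br)c(O)c(Br)c1 | intermediate
4 | bis(3,5-dibromo-4-hydroxyphenyl)methane, also named 4,4'-methylenebis(2,6-dibromophenol) | Oc1c(Br)cc(Cc2cc(Br)c(O)c(Br)c2)cc1Br | intermediate
5 | bis[3,5-dibromo-4-(methoxymethoxy)phenyl]methane | COCOc1c(Br)cc(Cc2cc(Br)c(OCOC)c(Br)c2)cc1Br | intermediate
6 | {3-bromo-5-[3,5-dibromo-4-(methoxymethoxy)benzyl]-2-(methoxymethoxy)phenyl}magnesium chloride (as LiCl complex), not isolated | COCOc1c(Br)cc(Cc2cc(Br)c(OCOC)c([Mg]Cl)c2)cc1Br | intermediate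
7 | 1,3-dibromo-5-[3-bromo-4-(methoxymethoxy)benzyl]-2-(methoxymethoxy)benzene, not isolated | COCOc1ccc(Cc2cc(Br)c(OCOC)c(Br)c2)cc1Br | intermediate
8 | 2,6-dibromo-4-(3-bromo-4-hydroxybenzyl)phenol (achiral) | Oc1ccc(Cc2cc(Br)c(O)c(Br)c2)cc1Br | target

Total step count: 3
Longest linear sequence: 3 steps

Steps most likely to fail

Step 3. The exchange has no substrate bias between the two insulated rings, so over-exchange on the second ring and incomplete conversion may occur side by side. The separation of phenols that differ by one bromine may then be tedious and the throughput per pass low. The fallback builds the unsymmetrical diarylmethane directly instead of desymmetrizing a symmetrical one. It sets out from compound 3, prepared here as an isolated solid by NaBH4 reduction (MeOH, 0 °C) of purchased 3,5-dibromo-4-hydroxybenzaldehyde F1. Compound 3 is then ionized with catalytic H2SO4 in AcOH in the presence of a large excess of 2-bromophenol F2. The para-hydroxybenzyl cation should be captured mainly at the carbon para to the hydroxyl group of F2 (Friedel–Crafts benzylation), which gives the tribromide without any statistical step. Excess F2 is removed by distillation, and the fallback comes back to the route at compound 8.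

Step 1. The electron-poor phenol may react sluggishly, so that the condensation stalls at the hydroxymethyl stage. Forcing it may bring on ring sulfonation or acid-promoted migration and loss of bromine. The fallback reverses the order of events, skeleton first and halogens second. It sets out from no numbered compound of the route but, in place of 1 and 2, from purchased bis(4-hydroxyphenyl)methane F3. Treatment with Br2 (4.1 equiv) in AcOH at 0 °C to rt should brominate all four positions ortho to the two hydroxyl groups, the para positions being occupied by the bridge. The fallback comes back to the route at compound 4.

Step 2. O-Alkylation of phenoxide oxygens that are flanked by two bromines and are weakly nucleophilic may stay incomplete, and the acetals may be lost during purification. The fallback dispenses with the protecting group and lets the phenoxides protect themselves. It sets out from compound 4, which n-BuLi (2.0 equiv, THF, −78 °C) should convert into the dilithium bis(phenolate) F4. A further portion of n-BuLi (0.9 equiv, −78 °C) should then effect a single bromine–lithium exchange to the ring-lithiated dilithium bis(phenolate) F5. Quenching with MeOH and aqueous HCl protonates the carbon and both oxygens, and the fallback comes back to the route at compound 8, passing over step 3 as well.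

Further compounds
F1 | step 3 | 3,5-dibromo-4-hydroxybenzaldehyde (purchased) | O=Cc1cc(Br)c(O)c(Br)c1
F2 | step 3 | 2-bromophenol (purchased) | Oc1ccccc1Br
F3 | step 1 | bis(4-hydroxyphenyl)methane (purchased) | Oc1ccc(Cc2ccc(O)cc2)cc1
F4 | step 2 | dilithium bis(phenolate) of bis(3,5-dibromo-4-hydroxyphenyl)methane | [Li]Oc1c(Br)cc(Cc2cc(Br)c(O[Li])c(Br)c2)cc1Br
F5 | step 2 | ring-lithiated dilithium bis(phenolate), lithium at the carbon that has lost bromine | [Li]Oc1c(Br)cc(Cc2cc(Br)c(O[Li])c([Li])c2)cc1Br
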